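## Retrosynthetic overview
1. Target 20 comes from one global desilylation of 19. Medioresinol is never an intermediate, and no phenol is coupled to a chiral C3 electrophile.
2. Key step: both THF rings of 19 (C8–C8′ and C7–O bonds; stereocentres C8′, C8, C7) form in one pot from the acyclic epoxy cinnamyl ether 18. The sequence is Cp2TiCl epoxide homolysis, 5-exo radical cyclisation, then I2-triggered etherification. The syringyl-side THF forms first (C–C bond) and the guaiacyl-side THF second (C–O bond).
3. 18 comes from Williamson union of epoxy alcohol 5 with cinnamyl bromide 17. Only the carbinol centre C7′ of 5 matters (Sharpless kinetic resolution). Bromide 17 already carries the full erythro 8″-O-4 unit.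
4. 17 comes from a C7″–C8″ disconnection: a Mg-catalysed, auxiliary-controlled anti-aldol of the ferulate-derived aryloxyacetyl imide 10 with TIPS-vanillin 12. The aryl ether is made earlier on an achiral CH2.

Assumption and numbering: C7–C9 is the guaiacyl half of the furofuran, C7′–C9′ the syringyl half, and C7″–C9″ the glycerol unit. The given SMILES reads as 7R,8S,7′R,8′S (exo,exo, antipodal to the (+)-pinoresinol series) and 7″R,8″S (erythro, which is anti in zig-zag notation).

## Route

**Step 1**
Reactants: 1 syringaldehyde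
Product: 2 3,5-dimethoxy-4-(triisopropylsilyloxy)benzaldehyde
Conditions: TIPSCl, imidazole, DMAP (cat.), DMF, 40 °C
Reagents that add atoms: TIPSCl, CC(C)[Si](Cl)(C(C)C)C(C)C
Why: Phenol O-silylation; the hindered aryl TIPS ether survives Grignard, alkoxide and Ti(III)/I2 conditions and is removed with all other silyl groups in the last step.

**Step 2**
Reactants: 2; 3 vinylmagnesium bromide
Product: 4 rac-1-[3,5-dimethoxy-4-(TIPSO)phenyl]prop-2-en-1-ol
Conditions: CH2=CHMgBr, THF, −78 → 0 °C; aq NH4Cl
Reagents that add atoms: vinylmagnesium bromide (3), C=C[Mg]Br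
Why: Grignard 1,2-addition supplies C8′/C9′; the product is deliberately racemic and is resolved in step 3.

**Step 3**
Reactants: 4
Product: 5 (S)-[3,5-dimethoxy-4-(TIPSO)phenyl][(2R)-oxiran-2-yl]methanol (erythro), separated from unreacted (S)-4
Conditions: Ti(OiPr)4 (0.2 eq), L-(+)-DIPT (0.24 eq), TBHP (0.45 eq, decane), 4 Å MS, CH2Cl2, −20 °C, stopped at about 45 % conversion
Reagents that add atoms: tert-butyl hydroperoxide, CC(C)(C)OO (adds O)
Why: Sharpless kinetic resolution; with L-(+)-DIPT the (R)-aryl vinyl carbinol (spatially the same as the fast-reacting (S)-alkyl vinyl carbinols, because aryl outranks vinyl in CIP) is epoxidised much faster and gives the erythro epoxy alcohol, which fixes C7′, while the epoxide centre is erased in step 13.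

**Step 4**
Reactants: 6 (S)-4-benzyloxazolidin-2-one; 7 bromoacetyl bromide
Product: 8 (S)-4-benzyl-3-(bromoacetyl)oxazolidin-2-one
Conditions: n-BuLi, THF, −78 °C; then BrCH2COBr, −78 → 0 °C
Reagents that add atoms: bromoacetyl bromide (7), BrCC(=O)Br
Why: N-acylation of the lithiated oxazolidinone occurs at the acyl bromide, which is far more electrophilic than the alkyl bromide.

**Step 5**
Reactants: 8; 9 methyl (E)-ferulate
Product: 10 (S)-4-benzyl-3-{2-[2-methoxy-4-((E)-3-methoxy-3-oxoprop-1-enyl)phenoxy]acetyl}oxazolidin-2-one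
Conditions: K2CO3, acetone, rt → 40 °C
Reagents that add atoms: none beyond the two reactants
Why: Williamson SN2 of the phenoxide on the activated α-bromo imide builds the 8″-O-4 ether on an achiral CH2, and anhydrous carbonate leaves the imide and enoate intact.

**Step 6**
Reactants: 11 vanillin
Product: 12 3-methoxy-4-(triisopropylsilyloxy)benzaldehyde
Conditions: TIPSCl, imidazole, DMF, rt
Reagents that add atoms: TIPSCl, CC(C)[Si](Cl)(C(C)C)C(C)C
Why: Phenol O-silylation masks the acidic OH and keeps the aldehyde anisaldehyde-like, which is the best aldehyde class for step 7.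

**Step 7**
Reactants: 10; 12
Product: 13 (4S)-4-benzyl-3-[(2R,3R)-2-aryloxy-3-(3-methoxy-4-TIPSO-phenyl)-3-(trimethylsilyloxy)propanoyl]oxazolidin-2-one (anti; aryloxy is the ferulate ring)
Conditions: MgCl2 (20 mol %), Et3N (2 eq), TMSCl (1.5 eq), EtOAc, rt, 24 h; neutral work-up
Reagents that add atoms: TMSCl, C[Si](C)(C)Cl
Why: Proposed new method: this extends the Evans Mg-halide-catalysed direct anti-aldol (known for N-alkanoyl oxazolidinones with non-enolisable aromatic aldehydes) to an aryloxyacetyl imide, where Mg chelates both imide carbonyls, Et3N soft-enolises the more acidic OCH2 to the chelated Z-enolate, the aldehyde adds anti to the benzyl group (alkylation-sense face) through a boat-like TS to give the anti aldolate, and TMSCl traps it irreversibly, setting C8″ and C7″ (2R,3R here, 8″S,7″R after reduction).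

**Step 8**
Reactants: 13
Product: 14 methyl (E)-3-[4-({(1R,2S)-1,3-dihydroxy-1-[3-methoxy-4-(TIPSO)phenyl]propan-2-yl}oxy)-3-methoxyphenyl]acrylate (erythro diol)
Conditions: NaBH4, THF–H2O (4:1), 0 °C → rt; then AcOH/THF/H2O, rt (TMS off); auxiliary recovered
Reagents that add atoms: none
Why: Chemoselective reductive cleavage of the activated N-acyl oxazolidinone leaves the conjugated methyl ester inert to NaBH4, the OTMS group blocks retro-aldol, and no stereocentre is touched (the C8″ descriptor changes R to S only through CIP ranking).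

**Step 9**
Reactants: 14
Product: 15 the 7″,9″-bis-O-TBS ether of 14
Conditions: TBSOTf (2.5 eq), 2,6-lutidine, CH2Cl2, −78 → 0 °C
Reagents that add atoms: TBSOTf, CC(C)(C)[Si](C)(C)OS(=O)(=O)C(F)(F)F
Why: Silyl triflate etherification under buffered cold conditions avoids benzylic ionisation and completes the all-silyl protecting scheme.

**Step 10**
Reactants: 15
Product: 16 the (E)-cinnamyl alcohol (CO2Me → CH2OH)
Conditions: DIBAL-H (2.3 eq), CH2Cl2, −78 °C; Rochelle salt
Reagents that add atoms: none
Why: DIBAL-H 1,2-reduction of the enoate preserves the E-alkene and all silyl ethers.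

**Step 11**
Reactants: 16
Product: 17 the (E)-cinnamyl bromide
Conditions: CBr4, PPh3, 2,6-lutidine, CH2Cl2, −20 °C; pentane trituration, used at once
Reagents that add atoms: CBr4, BrC(Br)(Br)Br (adds Br)
Why: The Appel reaction converts the only free (primary allylic) OH under essentially neutral conditions.

**Step 12**
Reactants: 5; 17
Product: 18 (1S)-[3,5-dimethoxy-4-(TIPSO)phenyl][(2R)-oxiranyl]methyl (E)-cinnamyl ether carrying the protected erythro 8″-O-4 unit
Conditions: 5 and 17 premixed, NaH (1.2 eq), TBAI (10 mol %), THF–DMF (5:1), 0 °C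
Reagents that add atoms: none beyond the two reactants
Why: In this Williamson etherification the alkoxide is trapped by the very reactive cinnamyl bromide as it forms in aprotic medium, which suppresses Payne rearrangement and silyl transfer, and C7′ is not involved in bond breaking.

**Step 13 (key step)**
Reactants: 18
Product: 19 fully silylated derivative of the target, a (1R,3aS,4R,6aS)-1,4-diaryl-tetrahydrofuro[3,4-c]furan (7R,8S,7′R,8′S,7″R,8″S)
Conditions: Cp2TiCl (3 eq, from Cp2TiCl2/Zn, decanted), THF, rt, slow addition, 0.01 M; then I2 (about 2.5 eq, to persistent colour), rt → 45 °C; aq NaH2PO4/Na2S2O3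
Reagents that add atoms: none (net isomerisation)
Why: Nugent–RajanBabu Ti(III) epoxide homolysis gives the planar β-titanoxy C8′ radical (either epoxide epimer would converge), which closes 5-exo onto the styrene through a Beckwith–Houk chair with the C7′ aryl pseudo-equatorial (7′,8′-trans and 8,8′-cis), after which the benzylic radical is captured as C–Ti, iodinolysis gives a p-alkoxybenzylic iodide, and the cis CH2O–Ti alkoxide displaces it with the aryl on the convex face (exo C7), the outcome established for simple furofurans made this way.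

**Step 14**
Reactants: 19
Product: 20 target
Conditions: TBAF/AcOH (1:1, 8 eq), THF, 0 °C → rt
Reagents that add atoms: none
Why: Buffered fluoride desilylation removes two aryl TIPS and two alkyl TBS groups together without the acid that epimerises furofurans or benzylic alcohols and without the free phenoxide that could trigger quinone methide formation.

## Compound list
1 | syringaldehyde | COc1cc(C=O)cc(OC)c1O | starting material
2 | 3,5-dimethoxy-4-(TIPSO)benzaldehyde | COc1cc(C=O)cc(OC)c1O[Si](C(C)C)(C(C)C)C(C)C | intermediate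
3 | vinylmagnesium bromide | C=C[Mg]Br | starting material
4 | rac-1-[3,5-dimethoxy-4-(TIPSO)phenyl]prop-2-en-1-ol | COc1cc(C(O)C=C)cc(OC)c1O[Si](C(C)C)(C(C)C)C(C)C | intermediate
5 | (S)-[3,5-dimethoxy-4-(TIPSO)phenyl][(2R)-oxiran-2-yl]methanol | O[C@H]([C@H]1CO1)c2cc(OC)c(O[Si](C(C)C)(C(C)C)C(C)C)c(OC)c2 | intermediate
6 | (S)-4-benzyloxazolidin-2-one | O=C1N[C@@H](Cc2ccccc2)CO1 | starting material
7 | bromoacetyl bromide | BrCC(=O)Br | starting material
8 | (S)-4-benzyl-3-(bromoacetyl)oxazolidin-2-one | O=C(CBr)N1[C@@H](Cc2ccccc2)COC1=O | intermediate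
9 | methyl (E)-ferulate | COC(=O)/C=C/c1ccc(O)c(OC)c1 | starting material
10 | ferulate-derived aryloxyacetyl imide | COC(=O)/C=C/c1ccc(OCC(=O)N2[C@@H](Cc3ccccc3)COC2=O)c(OC)c1 | intermediate
11 | vanillin | COc1cc(C=O)ccc1O | starting material
12 | 3-methoxy-4-(TIPSO)benzaldehyde | COc1cc(C=O)ccc1O[Si](C(C)C)(C(C)C)C(C)C | intermediate
13 | (2R,3R)-anti-aldol TMS ether | COc1cc([C@@H](O[Si](C)(C)C)[C@H](C(=O)N2[C@@H](Cc3ccccc3)COC2=O)Oc4ccc(/C=C/C(=O)OC)cc4OC)ccc1O[Si](C(C)C)(C(C)C)C(C)C | intermediate
14 | (7″R,8″S)-erythro diol enoate | COc1cc([C@@H](O)[C@H](CO)Oc2ccc(/C=C/C(=O)OC)cc2OC)ccc1O[Si](C(C)C)(C(C)C)C(C)C | intermediate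
15 | bis-TBS enoate | COc1cc([C@@H](O[Si](C)(C)C(C)(C)C)[C@H](CO[Si](C)(C)C(C)(C)C)Oc2ccc(/C=C/C(=O)OC)cc2OC)ccc1O[Si](C(C)C)(C(C)C)C(C)C | intermediate
16 | (E)-cinnamyl alcohol | COc1cc([C@@H](O[Si](C)(C)C(C)(C)C)[C@H](CO[Si](C)(C)C(C)(C)C)Oc2ccc(/C=C/CO)cc2OC)ccc1O[Si](C(C)C)(C(C)C)C(C)C | intermediate
17 | (E)-cinnamyl bromide | COc1cc([C@@H](O[Si](C)(C)C(C)(C)C)[C@H](CO[Si](C)(C)C(C)(C)C)Oc2ccc(/C=C/CBr)cc2OC)ccc1O[Si](C(C)C)(C(C)C)C(C)C | intermediate
18 | epoxy cinnamyl ether (cascade precursor) | COc1cc([C@@H](O[Si](C)(C)C(C)(C)C)[C@H](CO[Si](C)(C)C(C)(C)C)Oc2ccc(/C=C/CO[C@H]([C@H]3CO3)c4cc(OC)c(O[Si](C(C)C)(C(C)C)C(C)C)c(OC)c4)cc2OC)ccc1O[Si](C(C)C)(C(C)C)C(C)C | intermediate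
19 | tetrasilyl derivative of the target | COc1cc([C@@H](O[Si](C)(C)C(C)(C)C)[C@H](CO[Si](C)(C)C(C)(C)C)Oc2ccc([C@@H]3OC[C@@H]4[C@H]3CO[C@H]4c5cc(OC)c(O[Si](C(C)C)(C(C)C)C(C)C)c(OC)c5)cc2OC)ccc1O[Si](C(C)C)(C(C)C)C(C)C | intermediate
20 | target | COc1cc([C@@H](O)[C@H](CO)Oc2ccc([C@@H]3OC[C@@H]4[C@H]3CO[C@H]4c3cc(OC)c(O)c(OC)c3)cc2OC)ccc1O | target

## Summary
Total steps: 14.
Longest linear sequence: 10 (steps 4, 5, 7, 8, 9, 10, 11, 12, 13, 14, from 6 to 20).

**Steps most likely to fail**
1. **Step 7 (anti-aldol on an untested aryloxyacetyl imide).** The anti/syn ratio or the facial sense could be altered by chelation from the aryloxy or OMe oxygens.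
   - Fallback: use the (R)-auxiliary in the boron (Bu2BOTf/i-Pr2NEt) Evans syn-aldol, which works on aryloxyacetyl imides and gives the threo 7″S,8″S series.
   - After NaBH4 cleavage and selective 9″-O-silylation, invert C7″ by Mitsunobu esterification with 4-nitrobenzoic acid and then cleave the ester.
2. **Step 13 (Ti(III)/I2 cascade on a large, highly oxygenated substrate).** Possible problems are deoxygenation to the allyl ether, formation of the 8,8′-trans isomer that cannot close, and loss of the benzyl–Ti species before iodinolysis.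
   - Fallback: abandon the radical route. Ozonolyse enoate 15 to the aryl aldehyde and build the core by the polar lactone route.
   - That route is an aldol of the enolate of an enantiopure β-[syringyl(silyloxy)methyl]-γ-butyrolactone with the aldehyde, then LiAlH4 reduction, then MsCl/pyridine double benzylic cyclisation.
3. **Step 12 (union of a labile, electron-rich cinnamyl bromide with an epoxy alkoxide).** Risks are Payne rearrangement, silyl transfer and decomposition of the bromide.
   - Fallback: skip the bromide. Convert 16 to its methyl carbonate and join it to the zinc alkoxide of 5 (Et2Zn) by Pd(0)-catalysed, linear-selective Tsuji–Trost O-allylation under non-basic conditions.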